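**Plan**

- Retrosynthesis: the O1–C8a aryl ether of the pyran ring is cut first, then the C3–C4 bond (aldol), then the C2 oxidation level (imide to CH2OH), and last the aryl–CH2 bond of the ring-B arylacetic acid (malonate arylation).
- Forward: 2,3-dimethoxyphenol is taken to the benzyl-protected ring-B arylacetic acid and its N-acyl oxazolidinone. A syn-aldol with O-allylvanillin joins rings A and B through C3–C4, reduction gives the C2 carbinol, and the pyran ring (the only ring made) closes last, before debenzylation.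
- Enabling feature: ring A is a guaiacol with C7–OH next to C6–OMe and the side chain on C4a, para to C7–OH. The missing O1–C8a bond lies para to C6–OMe, which is the β-carbon of the C7 carbonyl once C6/C7 are oxidised to the o-quinone monoketal. C8a–H can therefore be etherified without a halogen, and loss of methanol returns the vanillin oxygenation.
- Stereochemistry: C3 and C4 are both set in the (R)-4-benzyloxazolidinone-controlled boron aldol. The syn adduct corresponds to the 3,4-trans chromanol (3S,4R), and no later step touches either centre.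

Key step: step 12

Remark: the C2 hydroxyl is carried as a triethylsilyl ether through the oxidation, because a free 3-hydroxypropyl chain para to the phenol would be expected to spirocyclise onto C4a (5-exo); fluoride releases it only after the monoketal has formed.

**Step 1**
Reactants: 1 2,3-dimethoxyphenol
Product: 2 2,3-dimethoxy-1,4-benzoquinone
Conditions: (KO3S)2NO (2.2 equiv), KH2PO4, H2O–acetone, 0 °C → rt
Reagents that add atoms: potassium nitrosodisulfonate (Fremy's salt), [K+].[K+].[O]N(S(=O)(=O)[O-])S(=O)(=O)[O-]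
Why: Teuber oxidation, in which the nitroxyl radical removes the phenolic hydrogen and a second equivalent delivers oxygen to the free para position, should give the p-quinone.

**Step 2**
Reactants: 2 2,3-dimethoxy-1,4-benzoquinone
Product: 4 1,4-bis(benzyloxy)-2,3-dimethoxybenzene, via 2,3-dimethoxyhydroquinone 3 (not isolated)
Conditions: Na2S2O4, Bu4NBr (cat.), THF–H2O, rt; then KOH, BnBr (2.5 equiv), rt
Reagents that add atoms: benzyl bromide, BrCc1ccccc1
Why: Dithionite reduction followed by phase-transfer Williamson etherification (one-pot reductive alkylation of a quinone) should benzylate both oxygens while excess dithionite keeps the hydroquinone from reoxidising.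

**Step 3**
Reactants: 4 1,4-bis(benzyloxy)-2,3-dimethoxybenzene
Product: 5 1,4-bis(benzyloxy)-5-bromo-2,3-dimethoxybenzene
Conditions: NBS (1.05 equiv), MeCN, 0 °C, dark
Reagents that add atoms: N-bromosuccinimide, O=C1CCC(=O)N1Br
Why: Electrophilic aromatic bromination of the tetra-alkoxybenzene can give only one monobromide because C5 and C6 are equivalent, and polar conditions in the dark avoid benzylic bromination.

**Step 4**
Reactants: 5 1,4-bis(benzyloxy)-5-bromo-2,3-dimethoxybenzene
Product: 6 diethyl 2-[2,5-bis(benzyloxy)-3,4-dimethoxyphenyl]propanedioate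
Conditions: CH2(CO2Et)2 (1.5 equiv), Pd(OAc)2 (2 mol %), t-Bu3P·HBF4 (4 mol %), K3PO4, toluene, 90 °C
Reagents that add atoms: diethyl malonate, CCOC(=O)CC(=O)OCC
Why: Palladium-catalysed α-arylation of a malonate with a bulky electron-rich trialkylphosphine is established for ortho-alkoxy, electron-rich aryl bromides and leaves benzyl ethers untouched.

**Step 5**
Reactants: 6 diethyl 2-[2,5-bis(benzyloxy)-3,4-dimethoxyphenyl]propanedioate
Product: 8 2-[2,5-bis(benzyloxy)-3,4-dimethoxyphenyl]acetic acid, via arylmalonic acid 7 (not isolated)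
Conditions: KOH, EtOH–H2O, 80 °C; then aq. HCl (pH 2), 80 °C
Reagents that add atoms: potassium hydroxide, [K+].[OH-]
Why: Saponification and thermal decarboxylation of the arylmalonic acid (malonic ester synthesis) should give the arylacetic acid under conditions that aryl benzyl ethers tolerate.

**Step 6**
Reactants: 8 2-[2,5-bis(benzyloxy)-3,4-dimethoxyphenyl]acetic acid; 9 (R)-4-benzyl-1,3-oxazolidin-2-one
Product: 11 (R)-4-benzyl-3-{2-[2,5-bis(benzyloxy)-3,4-dimethoxyphenyl]acetyl}-1,3-oxazolidin-2-one, via mixed pivalic anhydride 10 (not isolated)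
Conditions: PivCl, Et3N, THF, −20 °C; then 9, LiCl, −20 °C → rt
Reagents that add atoms: none
Why: N-Acylation of the oxazolidinone through the mixed pivalic anhydride with LiCl/Et3N activation is the standard mild route to N-acyl oxazolidinones and needs no strong base.

**Step 7**
Reactants: 12 vanillin
Product: 13 4-(allyloxy)-3-methoxybenzaldehyde
Conditions: allyl bromide, K2CO3, DMF, rt
Reagents that add atoms: allyl bromide, C=CCBr
Why: Williamson etherification of the phenoxide masks the phenol with a group that Pd(0) later removes in the presence of benzyl and silyl ethers.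

**Step 8**
Reactants: 11 (R)-4-benzyl-3-{2-[2,5-bis(benzyloxy)-3,4-dimethoxyphenyl]acetyl}-1,3-oxazolidin-2-one; 13 4-(allyloxy)-3-methoxybenzaldehyde
Product: 16 (R)-4-benzyl-3-[(2R,3R)-3-[4-(allyloxy)-3-methoxyphenyl]-2-[2,5-bis(benzyloxy)-3,4-dimethoxyphenyl]-3-hydroxypropanoyl]-1,3-oxazolidin-2-one, via (Z)-boron enolate 14 (not isolated), via boron aldolate 15 (not isolated)
Conditions: n-Bu2BOTf, i-Pr2NEt, CH2Cl2, −78 → 0 °C; 13, −78 → 0 °C; pH 7 buffer, MeOH, 30% H2O2, 0 °C
Reagents that add atoms: none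
Why: In the Evans syn-aldol the (Z)-dibutylboron enolate reacts through a Zimmerman–Traxler chair with the oxazolidinone dipole opposed to the enolate oxygen, so the aldehyde approaches the enolate face away from the benzyl group and sets both centres as (2R,3R), the future C3 (S) and C4 (R).

**Step 9**
Reactants: 16 (R)-4-benzyl-3-[(2R,3R)-3-[4-(allyloxy)-3-methoxyphenyl]-2-[2,5-bis(benzyloxy)-3,4-dimethoxyphenyl]-3-hydroxypropanoyl]-1,3-oxazolidin-2-one
Product: 17 (1R,2S)-1-[4-(allyloxy)-3-methoxyphenyl]-2-[2,5-bis(benzyloxy)-3,4-dimethoxyphenyl]propane-1,3-diol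
Conditions: LiBH4, MeOH (1 equiv), THF, 0 °C
Reagents that add atoms: none
Why: Reductive cleavage of the imide by LiBH4 at the exocyclic carbonyl gives the primary alcohol and returns the auxiliary without deprotonating the α-carbon (the descriptor at that carbon changes from R to S only through CIP priorities).

**Step 10**
Reactants: 17 (1R,2S)-1-[4-(allyloxy)-3-methoxyphenyl]-2-[2,5-bis(benzyloxy)-3,4-dimethoxyphenyl]propane-1,3-diol
Product: 18 (1R,2S)-1-[4-(allyloxy)-3-methoxyphenyl]-2-[2,5-bis(benzyloxy)-3,4-dimethoxyphenyl]-1,3-bis(triethylsilyloxy)propane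
Conditions: TESOTf (2.5 equiv), 2,6-lutidine, CH2Cl2, −78 → 0 °C
Reagents that add atoms: triethylsilyl trifluoromethanesulfonate, CC[Si](CC)(CC)OS(=O)(=O)C(F)(F)F
Why: Silyl triflate with 2,6-lutidine silylates both the primary and the hindered benzylic hydroxyl, masking the future nucleophile and protecting the benzylic carbinol from oxidative fragmentation.

**Step 11**
Reactants: 18 (1R,2S)-1-[4-(allyloxy)-3-methoxyphenyl]-2-[2,5-bis(benzyloxy)-3,4-dimethoxyphenyl]-1,3-bis(triethylsilyloxy)propane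
Product: 19 4-[(1R,2S)-2-[2,5-bis(benzyloxy)-3,4-dimethoxyphenyl]-1,3-bis(triethylsilyloxy)propyl]-2-methoxyphenol
Conditions: Pd(PPh3)4 (5 mol %), morpholine, THF, rt
Reagents that add atoms: none
Why: Tsuji–Trost deallylation, in which Pd(0) ionises the aryl allyl ether and morpholine traps the π-allyl complex, frees the phenol under near-neutral conditions that benzyl and silyl ethers survive.

**Step 12**
Reactants: 19 4-[(1R,2S)-2-[2,5-bis(benzyloxy)-3,4-dimethoxyphenyl]-1,3-bis(triethylsilyloxy)propyl]-2-methoxyphenol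
Product: 23 (3S,4R)-3-[2,5-bis(benzyloxy)-3,4-dimethoxyphenyl]-6-methoxychromane-4,7-diol, via bis-silyl quinone monoketal 20 (not isolated), via hydroxy quinone monoketal 21 (not isolated), via 4-O-silyl chromanol 22 (not isolated)
Conditions: PhI(OAc)2 (1.0 equiv), CH2Cl2–MeOH (9:1), 5 mM, 0 °C; then Bu4NF (4 equiv), THF, 0 °C → rt; AcOH quench
Reagents that add atoms: methanol, CO
Why: Proposed new method: PhI(OAc)2 oxidises the C7 phenol and methanol is captured at the methoxy-stabilised C6 to give the 6,6-dimethoxycyclohexa-2,4-dienone 20 while the C2 oxygen is still silylated, so it cannot spirocyclise onto C4a and the oxidant is spent before any electron-rich product phenol exists; fluoride, buffered by the acetic acid just released, then frees the C2 hydroxyl (21), which adds to C8a, the β-carbon of the C7 carbonyl, and 1,4-elimination of methanol across C8a–H and C6–OMe restores the arene with C6–OMe and C7–OH (22) before the excess fluoride removes the C4 silyl group. The closest known reaction types are the fluoride-triggered intramolecular aza- and carbon-Michael addition with rearomatisation on o-quinone monoketals and o-quinol acetates made from 2-methoxyphenols, and the amine-to-o-quinone closure of cyclodopa formation; an alkoxide closing a chroman in this way is the untested element. The pyran ring closes by 6-exo-trig oxa-Michael attack of O1 on C8a of the C8=C8a bond. No stereocentre is formed, and C3 and C4 are untouched because neither is acidic or ionisable while ring A is a dienone and the medium stays near neutral. The step needs attack at C8a (1,4) and not at C5 (1,6), which the ketal carbon next to C5 should enforce sterically; 5 mM dilution holds back Diels–Alder dimerisation of 20 and the low methanol content disfavours intermolecular methoxide addition.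

**Step 13**
Reactants: 23 (3S,4R)-3-[2,5-bis(benzyloxy)-3,4-dimethoxyphenyl]-6-methoxychromane-4,7-diol
Product: 24 (3S,4R)-3-(2,5-dihydroxy-3,4-dimethoxyphenyl)-6-methoxychromane-4,7-diol (CNP0163454.1)
Conditions: H2 (1 atm), 10% Pd/C, EtOAc, rt; filtration under Ar
Reagents that add atoms: none
Why: Hydrogenolysis of aryl benzyl ethers over Pd/C in a neutral aprotic solvent should be much faster than hydrogenolysis of the free C4 benzylic alcohol, and the hydrogen atmosphere protects the liberated hydroquinone.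

**Compound list**

1 | 2,3-dimethoxyphenol | COc1cccc(O)c1OC | starting material
2 | 2,3-dimethoxy-1,4-benzoquinone | COC1=C(OC)C(=O)C=CC1=O | intermediate
3 | 2,3-dimethoxybenzene-1,4-diol (2,3-dimethoxyhydroquinone) | COc1c(O)ccc(O)c1OC | intermediate (not isolated)
4 | 1,4-bis(benzyloxy)-2,3-dimethoxybenzene | COc1c(OCc2ccccc2)ccc(OCc2ccccc2)c1OC | intermediate
5 | 1,4-bis(benzyloxy)-5-bromo-2,3-dimethoxybenzene | COc1c(OCc2ccccc2)cc(Br)c(OCc2ccccc2)c1OC | intermediate
6 | diethyl 2-[2,5-bis(benzyloxy)-3,4-dimethoxyphenyl]propanedioate | CCOC(=O)C(C(=O)OCC)c1cc(OCc2ccccc2)c(OC)c(OC)c1OCc1ccccc1 | intermediate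
7 | 2-[2,5-bis(benzyloxy)-3,4-dimethoxyphenyl]propanedioic acid | OC(=O)C(C(=O)O)c1cc(OCc2ccccc2)c(OC)c(OC)c1OCc1ccccc1 | intermediate (not isolated)
8 | 2-[2,5-bis(benzyloxy)-3,4-dimethoxyphenyl]acetic acid | OC(=O)Cc1cc(OCc2ccccc2)c(OC)c(OC)c1OCc1ccccc1 | intermediate
9 | (R)-4-benzyl-1,3-oxazolidin-2-one | O=C1N[C@H](Cc2ccccc2)CO1 | starting material
10 | 2-[2,5-bis(benzyloxy)-3,4-dimethoxyphenyl]acetic pivalic anhydride | CC(C)(C)C(=O)OC(=O)Cc1cc(OCc2ccccc2)c(OC)c(OC)c1OCc1ccccc1 | intermediate (not isolated)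
11 | (R)-4-benzyl-3-{2-[2,5-bis(benzyloxy)-3,4-dimethoxyphenyl]acetyl}-1,3-oxazolidin-2-one | O=C1N(C(=O)Cc2cc(OCc3ccccc3)c(OC)c(OC)c2OCc2ccccc2)[C@H](Cc2ccccc2)CO1 | intermediate
12 | vanillin | COc1cc(C=O)ccc1O | starting material
13 | 4-(allyloxy)-3-methoxybenzaldehyde | C=CCOc1ccc(C=O)cc1OC | intermediate
14 | (R)-4-benzyl-3-[(Z)-2-[2,5-bis(benzyloxy)-3,4-dimethoxyphenyl]-1-(dibutylboranyloxy)ethenyl]-1,3-oxazolidin-2-one | CCCCB(CCCC)O/C(=C\c1cc(OCc2ccccc2)c(OC)c(OC)c1OCc1ccccc1)N1[C@H](Cc2ccccc2)COC1=O | intermediate (not isolated)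
15 | O-dibutylboranyl aldolate of 16 | O=C1N(C(=O)[C@H](c2cc(OCc3ccccc3)c(OC)c(OC)c2OCc2ccccc2)[C@@H](OB(CCCC)CCCC)c2ccc(OCC=C)c(OC)c2)[C@H](Cc2ccccc2)CO1 | intermediate (not isolated)
16 | (R)-4-benzyl-3-[(2R,3R)-3-[4-(allyloxy)-3-methoxyphenyl]-2-[2,5-bis(benzyloxy)-3,4-dimethoxyphenyl]-3-hydroxypropanoyl]-1,3-oxazolidin-2-one | O=C1N(C(=O)[C@H](c2cc(OCc3ccccc3)c(OC)c(OC)c2OCc2ccccc2)[C@@H](O)c2ccc(OCC=C)c(OC)c2)[C@H](Cc2ccccc2)CO1 | intermediate
17 | (1R,2S)-1-[4-(allyloxy)-3-methoxyphenyl]-2-[2,5-bis(benzyloxy)-3,4-dimethoxyphenyl]propane-1,3-diol | OC[C@H](c1cc(OCc2ccccc2)c(OC)c(OC)c1OCc1ccccc1)[C@@H](O)c1ccc(OCC=C)c(OC)c1 | intermediate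
18 | (1R,2S)-1-[4-(allyloxy)-3-methoxyphenyl]-2-[2,5-bis(benzyloxy)-3,4-dimethoxyphenyl]-1,3-bis(triethylsilyloxy)propane | CC[Si](CC)(CC)OC[C@H](c1cc(OCc2ccccc2)c(OC)c(OC)c1OCc1ccccc1)[C@@H](O[Si](CC)(CC)CC)c1ccc(OCC=C)c(OC)c1 | intermediate
19 | 4-[(1R,2S)-2-[2,5-bis(benzyloxy)-3,4-dimethoxyphenyl]-1,3-bis(triethylsilyloxy)propyl]-2-methoxyphenol | CC[Si](CC)(CC)OC[C@H](c1cc(OCc2ccccc2)c(OC)c(OC)c1OCc1ccccc1)[C@@H](O[Si](CC)(CC)CC)c1ccc(O)c(OC)c1 | intermediate (key-step precursor)
20 | 4-[(1R,2S)-2-[2,5-bis(benzyloxy)-3,4-dimethoxyphenyl]-1,3-bis(triethylsilyloxy)propyl]-6,6-dimethoxycyclohexa-2,4-dien-1-one | CC[Si](CC)(CC)OC[C@H](c1cc(OCc2ccccc2)c(OC)c(OC)c1OCc1ccccc1)[C@@H](O[Si](CC)(CC)CC)C1=CC(OC)(OC)C(=O)C=C1 | intermediate (not isolated)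
21 | 4-[(1R,2S)-2-[2,5-bis(benzyloxy)-3,4-dimethoxyphenyl]-3-hydroxy-1-(triethylsilyloxy)propyl]-6,6-dimethoxycyclohexa-2,4-dien-1-one | OC[C@H](c1cc(OCc2ccccc2)c(OC)c(OC)c1OCc1ccccc1)[C@@H](O[Si](CC)(CC)CC)C1=CC(OC)(OC)C(=O)C=C1 | intermediate (not isolated)
22 | (3S,4R)-3-[2,5-bis(benzyloxy)-3,4-dimethoxyphenyl]-6-methoxy-4-(triethylsilyloxy)chroman-7-ol | COc1cc2c(cc1O)OC[C@H](c1cc(OCc3ccccc3)c(OC)c(OC)c1OCc1ccccc1)[C@H]2O[Si](CC)(CC)CC | intermediate (not isolated)
23 | (3S,4R)-3-[2,5-bis(benzyloxy)-3,4-dimethoxyphenyl]-6-methoxychromane-4,7-diol | COc1cc2c(cc1O)OC[C@H](c1cc(OCc3ccccc3)c(OC)c(OC)c1OCc1ccccc1)[C@H]2O | intermediate (key-step product)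
24 | (3S,4R)-3-(2,5-dihydroxy-3,4-dimethoxyphenyl)-6-methoxychromane-4,7-diol | COc1cc2c(cc1O)OC[C@H](c1cc(O)c(OC)c(OC)c1O)[C@H]2O | target

**Step count and risks**

Total: 13 steps. Longest linear sequence: 12 steps (steps 1–6 and 8–13, from 2,3-dimethoxyphenol); step 7 is a one-step side branch.

Step 12 (proposed new method). Diels–Alder dimerisation of the dienone, conjugate addition at C5 or by methanol, or incomplete rearomatisation may overtake the 6-exo closure. The fallback forms the O1–C8a bond by known copper-catalysed intramolecular Ullmann etherification of an aryl bromide. It sets out from 11 and comes back at 23. Commercial 2-bromo-4-hydroxy-5-methoxybenzaldehyde (6-bromovanillin) would be O-allylated (allyl bromide, K2CO3, DMF) to 4-(allyloxy)-2-bromo-5-methoxybenzaldehyde F1. The boron aldol of step 8 with 11 should then give the syn adduct (R)-4-benzyl-3-[(2R,3R)-3-[4-(allyloxy)-2-bromo-5-methoxyphenyl]-2-[2,5-bis(benzyloxy)-3,4-dimethoxyphenyl]-3-hydroxypropanoyl]-1,3-oxazolidin-2-one F2. LiBH4 would give (1R,2S)-1-[4-(allyloxy)-2-bromo-5-methoxyphenyl]-2-[2,5-bis(benzyloxy)-3,4-dimethoxyphenyl]propane-1,3-diol F3. CuI, 1,10-phenanthroline and Cs2CO3 in toluene at 110 °C should close the pyran ring through the primary alkoxide, since the secondary hydroxyl could only form a four-membered ring, giving (3S,4R)-7-(allyloxy)-3-[2,5-bis(benzyloxy)-3,4-dimethoxyphenyl]-6-methoxychroman-4-ol F4. Pd(PPh3)4/morpholine would then remove the allyl group to give 23.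

Step 8. The aryl-stabilised boron enolate may add slowly to the electron-rich aldehyde and the aldolate may revert, eroding the syn selectivity. The fallback uses a chlorotitanium enolate of a different auxiliary with Lewis-acid activation of the aldehyde. It sets out from 8 and comes back at 17. DCC/DMAP coupling of 8 with commercial (R)-4-benzyl-1,3-thiazolidine-2-thione would give 1-[(R)-4-benzyl-2-thioxo-1,3-thiazolidin-3-yl]-2-[2,5-bis(benzyloxy)-3,4-dimethoxyphenyl]ethan-1-one F5. TiCl4, i-Pr2NEt and N-methylpyrrolidinone in CH2Cl2 at 0 °C, followed by 13, should give the same-sense syn adduct (2R,3R)-3-[4-(allyloxy)-3-methoxyphenyl]-1-[(R)-4-benzyl-2-thioxo-1,3-thiazolidin-3-yl]-2-[2,5-bis(benzyloxy)-3,4-dimethoxyphenyl]-3-hydroxypropan-1-one F6. NaBH4 in THF–EtOH cleaves the thioimide directly to 17.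

Step 13. Hydrogenolysis may also remove the electron-rich benzylic C4 oxygen, and the liberated hydroquinone may oxidise in air during work-up. The fallback changes the order of deprotection so that the C4 oxygen is silylated during hydrogenolysis. It sets out from 22, isolated by stopping the fluoride stage of step 12 with 1.1 equiv Bu4NF at −20 °C, and comes back at 24. H2 over Pd/C in EtOAc should give (3S,4R)-3-(2,5-dihydroxy-3,4-dimethoxyphenyl)-6-methoxy-4-(triethylsilyloxy)chroman-7-ol F7. Et3N·3HF in degassed THF would then cleave the silyl ether to give 24.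

**Further compounds**

F1 | step 12 | 4-(allyloxy)-2-bromo-5-methoxybenzaldehyde | C=CCOc1cc(Br)c(C=O)cc1OC
F2 | step 12 | (R)-4-benzyl-3-[(2R,3R)-3-[4-(allyloxy)-2-bromo-5-methoxyphenyl]-2-[2,5-bis(benzyloxy)-3,4-dimethoxyphenyl]-3-hydroxypropanoyl]-1,3-oxazolidin-2-one | O=C1N(C(=O)[C@H](c2cc(OCc3ccccc3)c(OC)c(OC)c2OCc2ccccc2)[C@@H](O)c2cc(OC)c(OCC=C)cc2Br)[C@H](Cc2ccccc2)CO1
F3 | step 12 | (1R,2S)-1-[4-(allyloxy)-2-bromo-5-methoxyphenyl]-2-[2,5-bis(benzyloxy)-3,4-dimethoxyphenyl]propane-1,3-diol | OC[C@H](c1cc(OCc2ccccc2)c(OC)c(OC)c1OCc1ccccc1)[C@@H](O)c1cc(OC)c(OCC=C)cc1Br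
F4 | step 12 | (3S,4R)-7-(allyloxy)-3-[2,5-bis(benzyloxy)-3,4-dimethoxyphenyl]-6-methoxychroman-4-ol | COc1cc2c(cc1OCC=C)OC[C@H](c1cc(OCc3ccccc3)c(OC)c(OC)c1OCc1ccccc1)[C@H]2O
F5 | step 8 | 1-[(R)-4-benzyl-2-thioxo-1,3-thiazolidin-3-yl]-2-[2,5-bis(benzyloxy)-3,4-dimethoxyphenyl]ethan-1-one | S=C1N(C(=O)Cc2cc(OCc3ccccc3)c(OC)c(OC)c2OCc2ccccc2)[C@H](Cc2ccccc2)CS1
F6 | step 8 | (2R,3R)-3-[4-(allyloxy)-3-methoxyphenyl]-1-[(R)-4-benzyl-2-thioxo-1,3-thiazolidin-3-yl]-2-[2,5-bis(benzyloxy)-3,4-dimethoxyphenyl]-3-hydroxypropan-1-one | S=C1N(C(=O)[C@H](c2cc(OCc3ccccc3)c(OC)c(OC)c2OCc2ccccc2)[C@@H](O)c2ccc(OCC=C)c(OC)c2)[C@H](Cc2ccccc2)CS1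
F7 | step 13 | (3S,4R)-3-(2,5-dihydroxy-3,4-dimethoxyphenyl)-6-methoxy-4-(triethylsilyloxy)chroman-7-ol | COc1cc2c(cc1O)OC[C@H](c1cc(O)c(OC)c(OC)c1O)[C@H]2O[Si](CC)(CC)CC
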